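**Falling rate.** The readings of Friday's flask show the target forming 8.05 times faster over the first 10.0 h than between 30.0 h and 60.0 h. Substrate turned into target gives a factor of 1.07 between those times, far less, so the slowing has another source.

| setting | Friday's | Monday's | flask |
|---|---|---|---|
| substrate | 3 M | 3 M | 3.0 M |
| precatalyst | 30 mM | 45 mM | 30 mM |
| temperature | 110 °C | 105 °C | 110 °C |
| remark | the very flask that is asked about, followed so far | run made earlier |  |
| time |  |  | 2.5 d |

| run | time / h | target / % |
|---|---|---|
| Friday's | 10.0 | 5.1 |
| Friday's | 20.0 | 6.8 |
| Friday's | 30.0 | 9.0 |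
| Friday's | 40.0 | 8.4 |
| Friday's | 48.0 | 8.8 |
| Friday's | 60.0 | 10.9 |
| Monday's | 0.417 | 0 |
| Monday's | 0.667 | 0 |
| Monday's | 1.00 | 0 |
| Monday's | 2.00 | 1.8 |
| Monday's | 3.00 | 0.4 |
| Monday's | 5.00 | 2.6 |

(readings scatter by 1 percentage point)

- summer: at 2.5 d add precatalyst, 100% of the amount charged, then wait 5.0 d
- spring: at 2.5 d take out 90% of the target then present, then wait 5.0 d
- midnight: change nothing and wait 5.0 d more
- dawn: at 2.5 d raise the temperature by 25 K, then wait 5.0 d

- target that was removed still counts
- the earlier runs were read with a standard deviation of 1 percentage point
- steps thought possible: substrate <-> other conformer; substrate + catalyst -> catalyst + target; catalyst + other conformer -> catalyst + isomer of the product; precatalyst -> catalyst; 2 catalyst <-> resting dimer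
- additions bring no volume worth counting

* target, in percent of the substrate first charged, at 2.5 d
* the option that brings most further target ("none" if no option brings more than 2 percentage points) (summer / spring / midnight / dawn / none)
* target present, with what was taken out counted in, in percent of the substrate first charged, after summer
* target present, with what was taken out counted in, in percent of the substrate first charged, after midnight

**Turned round.** For "none", waiting must bring no more than 2 percentage points. The late slope of Friday's flask, carried over 5.0 d, gives a gain of 7.6 points, which is 3.80 times that line. But two readings set this slope, so the gain carries a scatter of 5.7 points. The line stands 0.982 standard deviations below the gain.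

**Root factor.** Suppose the balance between catalyst and the resting dimer, the resting state, lies far on the side of the dimer. Then c(catalyst) goes as the square root of the charge. The root factor, the square root of the ratio of charges, is 1.41 for summer. If the rate of target follows c(catalyst), this reckoning gives summer a gain of 11 points.

**Forecast.** The forecast gives 10.3% now, 17% after midnight and 20.5% after summer, with dawn best: “dawn should bring the most, provided the pool survives”. Its gains of 6.7 points and 10 points lie below this reckoning's 7.6 points and 11 points.

**Equations.**

    substrate ⇌ other conformer (K = 2.10, k = 0.110 h⁻¹, Ea = 110 kJ mol⁻¹, ΔH = −31.0 kJ mol⁻¹)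
    substrate + catalyst → catalyst + target (k = 1.80 M⁻¹ h⁻¹, Ea = 104 kJ mol⁻¹)
    catalyst + other conformer → catalyst + isomer of the product (k = 1.00 M⁻¹ h⁻¹, Ea = 87.0 kJ mol⁻¹)
    precatalyst → catalyst (k = 0.160 h⁻¹, Ea = 130 kJ mol⁻¹)
    2 catalyst ⇌ resting dimer (K = 11000 M⁻¹, k = 47.0 M⁻¹ h⁻¹, Ea = 78.0 kJ mol⁻¹, ΔH = −46.0 kJ mol⁻¹)
    (constants at 110 °C)

**What came.** The flask gave 9.70% at 2.5 d, and dawn was best, bringing 49 points. In the flask, half of the turnover of substrate into other conformer up to 2.5 d was done by 3.94 h, and precatalyst stood at 38.3% of the catalyst charged at 6.00 h. At 30.0 h the resting dimer of the flask held 94.4% of the catalyst charged, and 4.83% stood as catalyst. Midnight brought 6.1 points, reaching 15.8%, and one root factor makes that gain 8.6 points, against 10 points for summer, which reached 20.0%. The neighbour flask with a quarter of the precatalyst is reckoned by two root factors at 4.88% and gave 4.84%.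

Readings and results were generated by integration for substances that don't exist; the scatter is artificial.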